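**Remark (assumption).** The target has no stereocentre, so the spiro intermediates are carried as racemates. Compounds 3, 9, 12 and 13 are taken as purchased. Electrophilic acylation of orcinol would favour the carbon next to the methyl group, so the acyl carbon is placed between the two oxygens by directed metalation instead.

## Structural features

The target is an achiral, fully aromatic diaryl ether. Ring A is a pentasubstituted methyl benzoate (C1 CO2Me, C2 ether oxygen, C3 OMe, C4 Cl, C5 OH, C6 H). Ring B is a tetrasubstituted benzoic acid (C1' ether oxygen, C3' CH3, C5' OH, C6' CO2H). The rings are joined only through the oxygen between C2 and C1', which has three ortho neighbours (CO2Me and OMe on ring A, CO2H on ring B), so a late aryl–oxygen coupling is unattractive. The target has no stereocentre; the only adjacent stereocentres on the route are C1 and C2 of the spiro intermediates, and both are erased later. Fragile points are the methyl ester that must survive beside a free acid, the 2,6-dioxygenated benzoic acid of ring B (prone to decarboxylation in hot acid), the aryl chloride (hydrogenolysis) and the single methyl ether that must stay while two phenols are freed. The real difficulty is regiochemical: five contiguous substituents on ring A with chlorine exactly between the methoxy and hydroxy carbons, and two carboxyl groups in different states on either side of a hindered ether. The key step uses two features. The oxygens on C3 and C5 with C4 between them are the footprint of a 1,1-dimethoxy-3-silyloxybutadiene (C3 to C6). The C1–C2 pair carrying the ester and the ether oxygen is the exocyclic alkene of a benzofuranone whose ketone carbon is the later C6' carboxyl.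

## Logic of the disconnections

**22 back to 21.** The benzyl–oxygen bond on the C5' oxygen is restored. The ring B phenol has to be masked through cycloaddition, chlorination and dehydrogenation, where a free phenol would be silylated, chlorinated or oxidized. Nothing is gained in skeleton, but every electrophilic step becomes site-selective. The forward demand is a debenzylation that spares the aryl chloride, the methyl ether and the methyl ester, so a Lewis acid with a cation scavenger is used and not hydrogenolysis.

**21 back to 20.** The carboxyl carbon on C6' is reconnected to C2 of ring A. This turns the hindered diaryl ether into an alkyl aryl ether at a spiro carbon and stores ring A as a cyclohexadienone. The aryl–oxygen bond is then never made by coupling, and the two carboxyl groups are differentiated automatically (one enters as an ester, the other is born as an acid). The forward demand is that hydroxide attacks the furanone ketone of 20 faster than the methyl ester or the methoxy-bearing carbon C3.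

**20 back to 19.** The C1=C6 double bond is saturated. The cycloaddition delivers ring A one oxidation level below the phenol, and this cut places the adjustment at the only position where hydrogens remain. The forward demand is a dehydrogenation across C6–C1 that tolerates the benzyl ether and the enol ether.

**19 back to 18.** The C4–Cl bond is cut. In 18, C4 is the α-carbon of a β-methoxy enone and the one strongly nucleophilic carbon of the molecule. Chlorination of the phenols of 21 or 22 could not distinguish C4 from C6 or from ring B. The forward demand is a mild source of electrophilic chlorine that leaves the benzyloxy arene alone.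

**18 back to 11 and 16.** The bonds C6–C1 and C3–C2 are cut. This removes ring A entirely and leaves an alkene and a four-carbon diene whose oxygen pattern already encodes C3-OMe and C5-oxygen. The forward demand is a [4+2] addition in which the CH2 terminus of 16 bonds to C1 of 11 and the acetal carbon to C2.

**11 back to 8 and 9.** The C1=C2 double bond is cut as an aldol condensation. This separates the ester carbon chain from the bicyclic ketone. The forward demand is only that the condensation product does not add a second molecule of 8.

**16 back to 14, then to 12 and 13.** The O–Si bond is cut first, then the C4–C5 bond (ring A numbering) between the ketene-acetal carbon and the acetyl carbonyl. Both fragments are two-carbon commodity chemicals. The forward demand is C-acylation without ketene formation and kinetic enol silylation at the methyl group.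

**8 back to 7, 5, 2 with 3, and 1.** The cuts are the benzyl ether, the furanone O–CH2 bond (a phenoxide displacing chloride), the bond between C6' and its acyl carbon, and the two acetal protecting groups. The aryl–acyl cut is made between the two oxygens because the symmetric 2 can be metalated only there. The forward demand is an acylating agent, 3, that stops at the ketone and keeps its chloride.

## Other disconnections considered

**Alternative 1:** Ring B is cut at C1'–C6' and C2'–C3'.
- Forward key step: the ethynyl ether A2, made from the ring A phenol A1, would be heated with the pyrone A3. An inverse-demand [4+2] addition would join the alkyne CH to the methyl-bearing C6 of the pyrone and the oxygen-bearing alkyne carbon to the ester-bearing C3. Loss of CO2 from the bridged lactone should give the tribenzyl diaryl ether A4, and one global debenzylation would finish.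
- In its favour: ring B appears directly at the aromatic level, with no transient stereocentre, no oxidation and no ring cleavage afterwards. The ether oxygen arrives as a phenol oxygen, so no hindered aryl–oxygen coupling is needed, which makes it the equal of the chosen plan on that point. Its endgame is one step against four, and there it is the better plan.
- Against it here: the key step does nothing for the contiguous pentasubstitution of ring A, which must be solved separately in A1, chlorine between two oxygens included. Turning a hindered phenol bearing a methyl ester and an aryl chloride into an ynol ether normally passes through a dichlorovinyl ether and an alkyllithium, which those groups tolerate poorly. The 4-alkoxy group deactivates A3 as an electron-poor diene, so a thermally fragile ynol ether would have to be heated strongly. Three benzyl groups must then be removed beside an aryl chloride.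
- Comparison: both plans rely on a polarized cycloaddition of predictable orientation (equal on mechanism). Structurally the chosen plan creates the ring A pattern in the key step, whereas this one needs it ready-made. Counting A1, A2 and A3, the total would probably be longer, although the endgame is shorter.

**Alternative 2:** Ring B is cut at C5'–C6'.
- Forward key step: the heptadienedioate A6 would come from conjugate addition of the ring A phenol A5 to an allenoate or alkynoate. KOC(CH3)3 would deprotonate the doubly allylic C2' methylene, and the vinylogous enolate would attack the methyl ester carbonyl C5' through C6' (a Dieckmann-type closure). Loss of methoxide and tautomerization would give the phenol A7, and one acid treatment would remove the tert-butyl ester and the methoxymethyl ether together.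
- In its favour: the closure mimics polyketide folding, ring B is again born aromatic with its phenol free, and the two carboxyl groups are told apart by tert-butyl against methyl. The single acidic endgame step is better than the four steps of the chosen plan.
- Against it here: it depends on a ready-made pentasubstituted phenol A5, as Alternative 1 does. The closure needs the Z geometry at C3'=C4'. The β-aryloxy enoate is a vinylogous carbonate from which alkoxide can expel the aryloxide. The ring A methyl ester is exposed to KOC(CH3)3 (transesterification, intermolecular Claisen), and attack through the γ-carbon can compete.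
- Comparison: on differentiation of the carboxyl groups the two plans are equal. On mechanism the chosen cycloaddition has fewer competing channels than a strongly basic enolate cascade. On step count this alternative wins after the key step and loses before it.

**Alternative 3:** Ring A is cut at C2–C1 and C2–C3, both bonds to the spiro carbon.
- Forward key step: the enolate of benzofuranone 8 (catalytic KOC(CH3)3) would add to one alkyne terminus of the diynone A8 and then to the other, each β to the ketone, the second addition being a 6-endo-dig closure. This should give the dechloro grisadienone A9. Chlorination at C4, hydroxide opening and debenzylation would follow.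
- In its favour: the strategy is the same as in the chosen plan (ether oxygen on the spiro carbon, acid by retro-Claisen opening). A9 is already at the dienone level, so the glyoxylate condensation, the diene synthesis and the dehydrogenation are saved. On paper it is shorter, and that is a real advantage.
- Against it here: A8 is a methoxyethynyl ketone flanked by an ynoate. It would have to be built from methoxyacetylene, is highly electrophilic and is liable to polymerize under alkoxide. The orientation of the first addition at the ynoate terminus (C1 is β to the ketone but α to the ester) is not assured. Chlorination would have to be done on the cross-conjugated dienone, where C4 is less nucleophilic than in 18 and ring B competes more.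
- Comparison: structurally the plans are equal. Mechanistically the chosen plan uses two stable, storable partners in a pericyclic step, against a base-sensitive double conjugate addition. Step economy favours this alternative only if A8 were at hand; with its preparation counted the advantage largely disappears.

Key step: step 8

## Route

Step 1
Reactants: 1 orcinol (5-methylbenzene-1,3-diol)
Product: 2 1,3-bis(methoxymethoxy)-5-methylbenzene
Conditions: MOMCl, i-Pr2NEt, CH2Cl2, 0 °C to rt
Reagents that add atoms: chloromethyl methyl ether, COCCl
Why: Double O-alkylation of the phenols under amine base; the two acetal ethers form the strongest cooperative directing pair for the metalation of step 2 and come off later under mild acid.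

Step 2
Reactants: 2 1,3-bis(methoxymethoxy)-5-methylbenzene; 3 2-chloro-N-methoxy-N-methylacetamide
Product: 5 2-chloro-1-[2,6-bis(methoxymethoxy)-4-methylphenyl]ethan-1-one, via aryllithium 4 (not isolated)
Conditions: n-BuLi, THF, 0 °C; then 3, −78 to 0 °C; aq. NH4Cl
Reagents that add atoms: none
Why: Directed ortho-metalation: both acetal oxygens chelate lithium, so deprotonation occurs only at the carbon between them (para to CH3), the position electrophilic acylation of 1 would not favour; Weinreb ketone synthesis then gives the chloromethyl ketone, the chelated tetrahedral intermediate preventing over-addition and leaving the chloride untouched at low temperature.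

Step 3
Reactants: 5 2-chloro-1-[2,6-bis(methoxymethoxy)-4-methylphenyl]ethan-1-one
Product: 7 4-hydroxy-6-methylbenzofuran-3(2H)-one, via dihydroxy chloroketone 6 (not isolated)
Conditions: HCl (cat.), MeOH, 50 °C; then NaOAc, reflux
Reagents that add atoms: none
Why: Acid-catalysed acetal exchange removes both protecting groups; acetate then forms the phenoxide, which displaces chloride in a 5-exo-tet intramolecular Williamson reaction (the standard coumaranone closure), and the symmetry of 6 makes the two hydroxyls equivalent.

Step 4
Reactants: 7 4-hydroxy-6-methylbenzofuran-3(2H)-one
Product: 8 4-(benzyloxy)-6-methylbenzofuran-3(2H)-one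
Conditions: BnBr (1 equiv), K2CO3, DMF, rt
Reagents that add atoms: benzyl bromide, BrCc1ccccc1
Why: Williamson O-benzylation of the only phenol; the phenol is far more acidic than the C2 methylene, so with a weak base and one equivalent of halide O-alkylation should precede C-alkylation, as in routine alkylations of hydroxybenzofuranones.

Step 5
Reactants: 8 4-(benzyloxy)-6-methylbenzofuran-3(2H)-one; 9 methyl glyoxylate
Product: 11 methyl (Z)-2-[4-(benzyloxy)-6-methyl-3-oxobenzofuran-2(3H)-ylidene]acetate, via aldol adduct 10 (not isolated)
Conditions: neutral Al2O3, CH2Cl2, rt
Reagents that add atoms: none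
Why: Aldol condensation of the acidic C2 methylene with a highly electrophilic aldehyde (aurone-type Knoevenagel condensation) followed by E1cB loss of water; the Z isomer (ester syn to the ring oxygen, away from the C3 carbonyl) is the thermodynamic one, and the non-basic surface limits conjugate addition of a second molecule of 8.

Step 6
Reactants: 12 1,1-dimethoxyethene; 13 acetyl chloride
Product: 14 4,4-dimethoxybut-3-en-2-one
Conditions: pyridine, Et2O, 0 °C to rt
Reagents that add atoms: none
Why: C-acylation of the electron-rich ketene acetal by the acylpyridinium ion gives a dimethoxycarbenium ion, which pyridine deprotonates to the push-pull acylketene acetal; pyridine is too weak a base to convert acetyl chloride into ketene.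

Step 7
Reactants: 14 4,4-dimethoxybut-3-en-2-one
Product: 16 1,1-dimethoxy-3-(trimethylsilyloxy)buta-1,3-diene, via lithium dienolate 15 (not isolated)
Conditions: LiN(i-Pr)2, THF, −78 °C; then Me3SiCl, −78 to 0 °C; distillation
Reagents that add atoms: chlorotrimethylsilane, C[Si](C)(C)Cl
Why: Kinetic deprotonation of the methyl ketone (the only enolizable position) and O-silylation of the cross-conjugated dienolate, a standard enol silylation giving the 2-silyloxydiene.

Step 8
Reactants: 11 methyl (Z)-2-[4-(benzyloxy)-6-methyl-3-oxobenzofuran-2(3H)-ylidene]acetate; 16 1,1-dimethoxy-3-(trimethylsilyloxy)buta-1,3-diene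
Product: 18 racemic spiro methoxycyclohexenone (benzofuranone C2 = ring A C2; ring A: C1 CH–CO2Me / C3 C–OMe / C4 =CH / C5 C=O / C6 CH2; CO2Me cis to the furanone oxygen), via silyl ketal cycloadduct 17 (not isolated)
Conditions: 16 (2.5 equiv), toluene, 110 °C, sealed tube; then 0.1 M HCl, THF, 0 °C
Reagents that add atoms: none
Why: This is a normal-electron-demand Diels–Alder reaction of a ketene-acetal siloxydiene with a 2-alkylidene benzofuran-3-one, the reaction type used to build grisan spirocycles. The HOMO of 16 is largest at its CH2 terminus and the LUMO of 11 is largest at the exocyclic carbon C1 (β to the aryl ketone), so bonding is concerted but asynchronous: C6–C1 leads, the developing charge at C2 is carried by an aromatic benzofuran-3-olate, and C3–C2 then closes. The ester on C1 pulls the other way, but it is the weaker acceptor, its β-carbon C2 already bears the donor oxygen, and approach of the CH2 terminus to the fully substituted C2 is the more hindered mode; these three factors secure the required orientation. Ring A closes by intermolecular [4+2] cycloaddition, two σ bonds forming a six-membered ring spiro-fused at C2. The new centres C1 and C2 are set relative to each other by suprafacial addition to the Z alkene (CO2Me cis to the ring oxygen); the product is racemic, and facial or endo/exo preferences do not matter because C1 becomes sp2 in step 10 and C2 in step 11. Cold dilute acid then hydrolyses the silyl enol ether to the C5 ketone, and the β-keto ketal loses methanol to give the C3 methoxy enone; short contact avoids hydrolysis to the diketone and avoids basic conditions that could expel the aryloxide β to the ester.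

Step 9
Reactants: 18 racemic spiro methoxycyclohexenone
Product: 19 racemic spiro chloro methoxycyclohexenone (as 18 with Cl on C4)
Conditions: NCS (1.05 equiv), MeCN, 0 °C to rt
Reagents that add atoms: N-chlorosuccinimide, O=C1CCC(=O)N1Cl
Why: Electrophilic α-chlorination of a vinylogous ester: C4 is the β-carbon of the enol ether and the most nucleophilic site, and the oxocarbenium intermediate loses the C4 proton to restore the enone; ring B is deactivated by its acyl group and should react more slowly under neutral conditions.

Step 10
Reactants: 19 racemic spiro chloro methoxycyclohexenone
Product: 20 racemic spiro chloro methoxy cyclohexadienone (ring A: C1(CO2Me)=C6H / C5 C=O / C4(Cl)=C3(OMe) / C2 spiro)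
Conditions: DDQ, TsOH (cat.), 1,4-dioxane, 100 °C
Reagents that add atoms: none
Why: DDQ dehydrogenation of an enone to the cross-conjugated dienone through the C5–C6 dienol and hydride transfer from C1, the reaction type used for 1,2-dehydrogenation of steroidal 4-en-3-ones; C6–C1 is the only place where two hydrogens can be lost because C2 is quaternary, and the C1 stereocentre disappears.

Step 11
Reactants: 20 racemic spiro chloro methoxy cyclohexadienone
Product: 21 2-(benzyloxy)-6-[3-chloro-4-hydroxy-2-methoxy-6-(methoxycarbonyl)phenoxy]-4-methylbenzoic acid
Conditions: LiOH (2.2 equiv), THF/H2O, 0 °C; then 1 M HCl, 0 °C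
Reagents that add atoms: lithium hydroxide, [Li+].[OH-]
Why: Retro-Claisen acyl cleavage of a non-enolizable vinylogous β-diketone: hydroxide adds to the strained furanone ketone and the tetrahedral intermediate expels C2 as the aromatic phenoxide of ring A, the known hydrolytic opening of grisadienones to diaryl ethers; the hindered methyl ester on the resulting dianion should saponify much more slowly at 0 °C, and the spiro stereocentre is erased.

Step 12
Reactants: 21 2-(benzyloxy)-6-[3-chloro-4-hydroxy-2-methoxy-6-(methoxycarbonyl)phenoxy]-4-methylbenzoic acid
Product: 22 2-[3-chloro-4-hydroxy-2-methoxy-6-(methoxycarbonyl)phenoxy]-6-hydroxy-4-methylbenzoic acid (target)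
Conditions: BCl3 (4 equiv), C6HMe5, CH2Cl2, −78 °C; then H2O
Reagents that add atoms: none
Why: Lewis-acid debenzylation: BCl3 coordinates the benzyl ether oxygen next to the carboxyl group and the benzyl cation is trapped by pentamethylbenzene (Friedel–Crafts alkylation), which prevents C-benzylation of the phenols; at −78 °C the methyl ether (not ortho to a carbonyl), the methyl ester and the aryl chloride should remain.

## Compound list

1 | orcinol (5-methylbenzene-1,3-diol) | Cc1cc(O)cc(O)c1 | starting material
2 | 1,3-bis(methoxymethoxy)-5-methylbenzene | COCOc1cc(C)cc(OCOC)c1 | intermediate
3 | 2-chloro-N-methoxy-N-methylacetamide | CON(C)C(=O)CCl | starting material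
4 | [2,6-bis(methoxymethoxy)-4-methylphenyl]lithium (formed in the flask, not isolated) | [Li]c1c(OCOC)cc(C)cc1OCOC | intermediate
5 | 2-chloro-1-[2,6-bis(methoxymethoxy)-4-methylphenyl]ethan-1-one | COCOc1cc(C)cc(OCOC)c1C(=O)CCl | intermediate
6 | 2-chloro-1-(2,6-dihydroxy-4-methylphenyl)ethan-1-one (formed in the flask, not isolated) | Cc1cc(O)c(C(=O)CCl)c(O)c1 | intermediate
7 | 4-hydroxy-6-methylbenzofuran-3(2H)-one | Cc1cc(O)c2C(=O)COc2c1 | intermediate
8 | 4-(benzyloxy)-6-methylbenzofuran-3(2H)-one | Cc1cc(OCc2ccccc2)c2C(=O)COc2c1 | intermediate
9 | methyl glyoxylate | COC(=O)C=O | starting material
10 | methyl 2-[4-(benzyloxy)-6-methyl-3-oxo-2,3-dihydrobenzofuran-2-yl]-2-hydroxyacetate (mixture of diastereomers; formed in the flask, not isolated) | COC(=O)C(O)C1Oc2cc(C)cc(OCc3ccccc3)c2C1=O | intermediate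
11 | methyl (Z)-2-[4-(benzyloxy)-6-methyl-3-oxobenzofuran-2(3H)-ylidene]acetate | COC(=O)/C=C1\Oc2cc(C)cc(OCc3ccccc3)c2C1=O | intermediate
12 | 1,1-dimethoxyethene | C=C(OC)OC | starting material
13 | acetyl chloride | CC(=O)Cl | starting material
14 | 4,4-dimethoxybut-3-en-2-one | CC(=O)C=C(OC)OC | intermediate
15 | lithium 4,4-dimethoxybuta-1,3-dien-2-olate (formed in the flask, not isolated) | [Li]OC(=C)C=C(OC)OC | intermediate
16 | 1,1-dimethoxy-3-(trimethylsilyloxy)buta-1,3-diene | COC(OC)=CC(=C)O[Si](C)(C)C | intermediate
17 | silyl ketal cycloadduct (racemic, one enantiomer drawn; formed in the flask, not isolated): 4-(benzyloxy)-6-methylbenzofuran-3(2H)-one spiro-fused at C2 to ring A with C1 CH–CO2Me, C3 C(OMe)2, C4 =CH, C5 =C–OSiMe3, C6 CH2; CO2Me cis to the furanone oxygen | COC(=O)[C@@H]1CC(O[Si](C)(C)C)=CC(OC)(OC)[C@]12Oc3cc(C)cc(OCc4ccccc4)c3C2=O | intermediate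
18 | spiro methoxycyclohexenone (racemic, one enantiomer drawn): same spiro skeleton, ring A with C1 CH–CO2Me, C3 C–OMe, C4 =CH, C5 C=O, C6 CH2; CO2Me cis to the furanone oxygen | COC(=O)[C@@H]1CC(=O)C=C(OC)[C@]12Oc3cc(C)cc(OCc4ccccc4)c3C2=O | intermediate
19 | spiro chloro methoxycyclohexenone (racemic, one enantiomer drawn): as 18 with Cl on C4 | COC(=O)[C@@H]1CC(=O)C(Cl)=C(OC)[C@]12Oc3cc(C)cc(OCc4ccccc4)c3C2=O | intermediate
20 | spiro chloro methoxy cyclohexadienone (racemic, one enantiomer drawn): ring A with C1(CO2Me)=C6H, C5 C=O, C4(Cl)=C3(OMe), C2 spiro | COC(=O)C1=CC(=O)C(Cl)=C(OC)[C@]12Oc3cc(C)cc(OCc4ccccc4)c3C2=O | intermediate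
21 | 2-(benzyloxy)-6-[3-chloro-4-hydroxy-2-methoxy-6-(methoxycarbonyl)phenoxy]-4-methylbenzoic acid | COC(=O)c1cc(O)c(Cl)c(OC)c1Oc1cc(C)cc(OCc2ccccc2)c1C(=O)O | intermediate
22 | 2-[3-chloro-4-hydroxy-2-methoxy-6-(methoxycarbonyl)phenoxy]-6-hydroxy-4-methylbenzoic acid | COC(=O)c1cc(O)c(Cl)c(OC)c1Oc1cc(C)cc(O)c1C(=O)O | target

## Step count and least certain steps

Total: 12 steps. Longest linear sequence: 10 steps (steps 1 to 5, then 8 to 12, from 1); the diene branch (steps 6 and 7) joins at step 8.

**Step 8 (key step).** The most likely failure is a sluggish cycloaddition at a trisubstituted, oxygen-bearing alkene, so that thermal decay or desilylation of the diene wins, or a stepwise addition that stops at the open-chain stage. Reversed orientation is the less likely failure. The fallback sets out from 11 and the lithium dienolate 15 (step 7 before silylation) and replaces the pericyclic step by an anionic two-stage annulation. At −78 °C in THF, 15 should add through its CH2 terminus to C1 of 11 and give, after protonation, the Michael adduct methyl 2-[4-(benzyloxy)-6-methyl-3-oxo-2,3-dihydrobenzofuran-2-yl]-6,6-dimethoxy-4-oxohex-5-enoate F1. With catalytic KOC(CH3)3 in THF at 0 °C the benzofuranone enolate of F1 should close on the dimethoxy carbon of the acylketene acetal (6-endo-trig conjugate addition) and lose methoxide. The route is rejoined at 18.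

**Step 10.** The most likely failure is slow hydride transfer from C1, which carries the ester, with competing oxidation at the benzylic CH2 of the ether or acid-induced loss of the enol ether on prolonged heating. The fallback sets out from 19. Soft enolization (Me3SiOTf, Et3N, CH2Cl2, 0 °C) should give the silyl dienol ether F2 (19 with C5–OSiMe3 and a C5=C6 double bond). Saegusa–Ito oxidation of F2 with Pd(OAc)2 in MeCN at rt should then give the dienone. The route is rejoined at 20.

**Step 9.** The most likely failure is competing chlorination of the benzyloxy-substituted ring B, or a second chlorination at C6 through the enol. The fallback brings the chlorine in with the diene and sets out from 14. NCS in CH2Cl2 should chlorinate the nucleophilic α-carbon to give 3-chloro-4,4-dimethoxybut-3-en-2-one F3. Enol silylation as in step 7 should give 2-chloro-1,1-dimethoxy-3-(trimethylsilyloxy)buta-1,3-diene F4. Cycloaddition of F4 with 11 under the conditions of step 8 should give the chlorinated silyl ketal cycloadduct F5, and the same cold acidic work-up should deliver the chloro enone. The route is rejoined at 19.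

**Step 11.** The most likely failure is competing saponification of the ring A methyl ester, addition of hydroxide at the methoxy-bearing C3 with loss of the methyl enol ether, or decarboxylation during acidification. The fallback sets out from 20 and avoids water. Benzyl alcohol with catalytic KOC(CH3)3 in THF at −20 °C should open the ketone in the same retro-Claisen sense and give benzyl 2-(benzyloxy)-6-[3-chloro-4-hydroxy-2-methoxy-6-(methoxycarbonyl)phenoxy]-4-methylbenzoate F6. The BCl3/C6HMe5 conditions of step 12 should then cleave the benzyl ester and the benzyl ether together. The route is rejoined at 22.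

## Further compounds

F1 | step 8 | methyl 2-[4-(benzyloxy)-6-methyl-3-oxo-2,3-dihydrobenzofuran-2-yl]-6,6-dimethoxy-4-oxohex-5-enoate (mixture of diastereomers) | COC(=O)C(CC(=O)C=C(OC)OC)C1Oc2cc(C)cc(OCc3ccccc3)c2C1=O
F2 | step 10 | silyl dienol ether of 19 (racemic, one enantiomer drawn; ring A with C1 CH–CO2Me, C6H=C5–OSiMe3, C4(Cl)=C3(OMe)) | COC(=O)[C@@H]1C=C(O[Si](C)(C)C)C(Cl)=C(OC)[C@]12Oc3cc(C)cc(OCc4ccccc4)c3C2=O
F3 | step 9 | 3-chloro-4,4-dimethoxybut-3-en-2-one | CC(=O)C(Cl)=C(OC)OC
F4 | step 9 | 2-chloro-1,1-dimethoxy-3-(trimethylsilyloxy)buta-1,3-diene | COC(OC)=C(Cl)C(=C)O[Si](C)(C)C
F5 | step 9 | chlorinated silyl ketal cycloadduct (racemic, one enantiomer drawn; as 17 with Cl on C4) | COC(=O)[C@@H]1CC(O[Si](C)(C)C)=C(Cl)C(OC)(OC)[C@]12Oc3cc(C)cc(OCc4ccccc4)c3C2=O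
F6 | step 11 | benzyl 2-(benzyloxy)-6-[3-chloro-4-hydroxy-2-methoxy-6-(methoxycarbonyl)phenoxy]-4-methylbenzoate | COC(=O)c1cc(O)c(Cl)c(OC)c1Oc1cc(C)cc(OCc2ccccc2)c1C(=O)OCc1ccccc1
A1 | alternative 1 | methyl 5-(benzyloxy)-4-chloro-2-hydroxy-3-methoxybenzoate | COC(=O)c1cc(OCc2ccccc2)c(Cl)c(OC)c1O
A2 | alternative 1 | methyl 5-(benzyloxy)-4-chloro-2-(ethynyloxy)-3-methoxybenzoate | COC(=O)c1cc(OCc2ccccc2)c(Cl)c(OC)c1OC#C
A3 | alternative 1 | benzyl 4-(benzyloxy)-6-methyl-2-oxo-2H-pyran-3-carboxylate | Cc1cc(OCc2ccccc2)c(C(=O)OCc2ccccc2)c(=O)o1
A4 | alternative 1 | benzyl 2-(benzyloxy)-6-[4-(benzyloxy)-3-chloro-2-methoxy-6-(methoxycarbonyl)phenoxy]-4-methylbenzoate | COC(=O)c1cc(OCc2ccccc2)c(Cl)c(OC)c1Oc1cc(C)cc(OCc2ccccc2)c1C(=O)OCc1ccccc1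
A5 | alternative 2 | methyl 4-chloro-2-hydroxy-3-methoxy-5-(methoxymethoxy)benzoate | COC(=O)c1cc(OCOC)c(Cl)c(OC)c1O
A6 | alternative 2 | 1-tert-butyl 7-methyl (5Z)-3-[3-chloro-2-methoxy-6-(methoxycarbonyl)-4-(methoxymethoxy)phenoxy]-5-methylhepta-2,5-dienedioate (geometry at C2=C3 immaterial) | COC(=O)c1cc(OCOC)c(Cl)c(OC)c1OC(=CC(=O)OC(C)(C)C)C/C(C)=C\C(=O)OC
A7 | alternative 2 | tert-butyl 2-[3-chloro-2-methoxy-6-(methoxycarbonyl)-4-(methoxymethoxy)phenoxy]-6-hydroxy-4-methylbenzoate | COC(=O)c1cc(OCOC)c(Cl)c(OC)c1Oc1cc(C)cc(O)c1C(=O)OC(C)(C)C
A8 | alternative 3 | methyl 6-methoxy-4-oxohexa-2,5-diynoate | COC#CC(=O)C#CC(=O)OC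
A9 | alternative 3 | dechloro spiro grisadienone benzyl ether (racemic, one enantiomer drawn; 20 without Cl) | COC(=O)C1=CC(=O)C=C(OC)[C@]12Oc3cc(C)cc(OCc4ccccc4)c3C2=O
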